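**Retrosynthetic overview**
1. Kazinol N (10) ⇒ bromochromenol 8 + allylphenol 2: the sp2–sp3 bond at C6 of the chromene is made last by B-alkyl Suzuki coupling; ring A is bought intact.
2. 8 ⇒ salicylaldehyde 5: the pyran ring is closed through its O1–C2 bond (C–O, key step) by oxa-6π electrocyclization of vinyl ortho-quinone methide 7, generated from 5 and an alkenylboronic acid (proposed new catechol-anchored annulation).
3. 5 ⇒ dibromo aldehyde 4: the prenyl group enters by Stille coupling at the bromine ortho to the formyl group.
4. 4 ⇒ symmetric 4,5-dibromocatechol 3 by ortho-formylation; the symmetry of 3 allows only one regioisomer.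
5. Ring order: both benzene rings are purchased; the pyran ring (step 4) is the only ring formed; no protecting groups are used.

Assumption: the target SMILES has no stereocentre (the molecule is achiral), so "single enantiomer" calls for no stereocontrol.

**Route**

Step 1
Reactants: 1 4-bromo-3-methoxyphenol
Product: 2 3-methoxy-4-(prop-2-en-1-yl)phenol
Conditions: allyl-B(pin) (1.5 equiv), Pd(dppf)Cl2 (3 mol%), K2CO3 (3 equiv), 1,4-dioxane/H2O 5:1, 80 °C
Reagents that add atoms: allylboronic acid pinacol ester, C=CCB1OC(C)(C)C(C)(C)O1
Why: Suzuki–Miyaura allylation, in which zerovalent palladium inserts into the C–Br bond and the allyl group is transferred from boron; the free phenol is tolerated under aqueous carbonate.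

Step 2
Reactants: 3 4,5-dibromobenzene-1,2-diol
Product: 4 5,6-dibromo-2,3-dihydroxybenzaldehyde
Conditions: MgCl2 (3 equiv), Et3N (6 equiv), (CH2O)n (4 equiv), MeCN, reflux; then 1 M HCl
Reagents that add atoms: paraformaldehyde (as formaldehyde), C=O
Why: magnesium-mediated ortho-formylation (Casnati–Skattebøl reaction), in which the magnesium catecholate delivers formaldehyde to the carbon ortho to oxygen and a second formaldehyde oxidises the benzylic alkoxide to the aldehyde; the two free positions of 3 are equivalent, so only one regioisomer can form.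

Step 3
Reactants: 4 5,6-dibromo-2,3-dihydroxybenzaldehyde
Product: 5 5-bromo-2,3-dihydroxy-6-(3-methylbut-2-en-1-yl)benzaldehyde
Conditions: Bu3SnCH2CH=CMe2 (1.2 equiv), Pd2(dba)3 (2.5 mol%), P(2-furyl)3 (10 mol%), DMF, 80 °C, argon
Reagents that add atoms: tributyl(3-methylbut-2-en-1-yl)stannane, CCCC[Sn](CCCC)(CCCC)CC=C(C)C
Why: site-selective Stille coupling, because oxidative addition of zerovalent palladium is much faster at the C–Br bond ortho to the electron-withdrawing formyl group than at the one para to a hydroxyl, and the prenyl group is delivered at its unsubstituted terminus; allylstannanes do not add to the aldehyde without a Lewis acid.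

Step 4
Reactants: 5 5-bromo-2,3-dihydroxy-6-(3-methylbut-2-en-1-yl)benzaldehyde
Product: 8 6-bromo-2,2-dimethyl-5-(3-methylbut-2-en-1-yl)-2H-chromen-8-ol, via allylic dibenzylamine 6 (not isolated), via ortho-quinone methide 7 (not isolated)
Conditions: (2-methylprop-1-en-1-yl)boronic acid (1.5 equiv), Bn2NH (30 mol%), 1,4-dioxane, 90 °C; aqueous work-up
Reagents that add atoms: (2-methylprop-1-en-1-yl)boronic acid, CC(C)=CB(O)O
Why: Proposed new method: the catechol of 5 esterifies the alkenylboronic acid so that boron sits on O2 beside the formyl group, dibenzylamine turns the aldehyde into a hemiaminal whose oxygen completes a tetracoordinate boronate and ionises to the iminium, the 2-methylprop-1-enyl group then migrates from boron to the iminium carbon inside this chelate to give 6, and at 90 °C the benzylic amine is expelled to form vinyl ortho-quinone methide 7, whose oxa-6π electrocyclization makes the pyran O1–C2 bond and frees the amine for the next turnover; the closest known reaction type is the amine-catalysed Petasis borono-Mannich condensation of simple salicylaldehydes with alkenylboronic acids to 2H-chromenes, and what is new is its use on a 2,3-dihydroxybenzaldehyde with the catechol as boron anchor and a formyl group flanked by two ortho substituents.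

Step 5
Reactants: 2 3-methoxy-4-(prop-2-en-1-yl)phenol; 8 6-bromo-2,2-dimethyl-5-(3-methylbut-2-en-1-yl)-2H-chromen-8-ol
Product: 10 Kazinol N, via bis(9-BBN) borane 9 (not isolated)
Conditions: 2 (1.3 equiv), 9-BBN (0.5 M in THF, 2.2 equiv per 2), 0 °C to rt; then 8, Pd(OAc)2 (5 mol%), SPhos (10 mol%), K3PO4 (3 M aq, 4 equiv), THF, 65 °C
Reagents that add atoms: none
Why: hydroboration followed by B-alkyl Suzuki–Miyaura coupling, in which 9-BBN adds anti-Markovnikov to the terminal allyl alkene only (one further equivalent is taken up by the phenol as a borinate) and the primary alkylborane couples with the aryl bromide of 8 without touching the trisubstituted prenyl or chromene double bonds.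

**Compound list**
1 | 4-bromo-3-methoxyphenol | COc1cc(O)ccc1Br | starting material
2 | 3-methoxy-4-(prop-2-en-1-yl)phenol | COc1cc(O)ccc1CC=C | intermediate
3 | 4,5-dibromobenzene-1,2-diol | Oc1cc(Br)c(Br)cc1O | starting material
4 | 5,6-dibromo-2,3-dihydroxybenzaldehyde | O=Cc1c(O)c(O)cc(Br)c1Br | intermediate
5 | 5-bromo-2,3-dihydroxy-6-(3-methylbut-2-en-1-yl)benzaldehyde | CC(C)=CCc1c(Br)cc(O)c(O)c1C=O | intermediate
6 | 5-bromo-3-[1-(dibenzylamino)-3-methylbut-2-en-1-yl]-4-(3-methylbut-2-en-1-yl)benzene-1,2-diol (racemic, not isolated; boron-bound at the catechol in the flask) | CC(C)=CCc1c(Br)cc(O)c(O)c1C(C=C(C)C)N(Cc1ccccc1)Cc1ccccc1 | intermediate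
7 | (6Z)-4-bromo-2-hydroxy-5-(3-methylbut-2-en-1-yl)-6-(3-methylbut-2-en-1-ylidene)cyclohexa-2,4-dien-1-one (not isolated) | O=C1C(O)=CC(Br)=C(CC=C(C)C)/C1=C/C=C(C)C | intermediate
8 | 6-bromo-2,2-dimethyl-5-(3-methylbut-2-en-1-yl)-2H-chromen-8-ol | CC1(C)C=Cc2c(CC=C(C)C)c(Br)cc(O)c2O1 | intermediate
9 | 9-{3-[4-(9-borabicyclo[3.3.1]nonan-9-yloxy)-2-methoxyphenyl]propyl}-9-borabicyclo[3.3.1]nonane (not isolated) | COc1cc(OB2C3CCCC2CCC3)ccc1CCCB1C2CCCC1CCC2 | intermediate
10 | Kazinol N, 6-[3-(4-hydroxy-2-methoxyphenyl)propyl]-2,2-dimethyl-5-(3-methylbut-2-en-1-yl)-2H-chromen-8-ol | COc1cc(O)ccc1CCCc1cc(O)c2c(c1CC=C(C)C)C=CC(C)(C)O2 | target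

**Step count and risks**
Total steps: 5. Longest linear sequence: 4 (3 → 4 → 5 → 8 → 10); step 1 is a one-step side branch.

The three steps most likely to fail:

- **Step 2.** The magnesium salt of an electron-poor catechol may be poorly soluble, react sluggishly or formylate twice. The fallback sets out from 3 and comes back at 4. Compound 3 is protected with MOMCl and i-Pr2NEt as 1,2-dibromo-4,5-bis(methoxymethoxy)benzene F1. F1 is deprotonated between bromine and oxygen with LiN(i-Pr)2 in THF at −78 °C (an amide base, so no bromine–lithium exchange) and quenched with DMF to give 5,6-dibromo-2,3-bis(methoxymethoxy)benzaldehyde F2. HCl in methanol then removes both acetals to give 4.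

- **Step 3.** Prenyl transfer at a carbon flanked by a formyl group and a bromine may be slow, may give some branched (1,1-dimethylallyl) isomer, or may be accompanied by coupling at the other bromine. The fallback sets out from 4 and comes back at 5. Stille coupling with Bu3SnCH2CH=CH2 under the same catalyst puts in the small allyl group, which transfers faster and has no branched isomer, to give 5-bromo-2,3-dihydroxy-6-(prop-2-en-1-yl)benzaldehyde F3. Cross-metathesis of F3 with excess 2-methylbut-2-ene (second-generation Grubbs catalyst, CH2Cl2, 40 °C) then converts allyl into prenyl and gives 5.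

- **Step 4 (the proposed new step).** Iminium formation at the doubly ortho-substituted aldehyde may be slow, the boron-activated aldehyde or iminium may close onto the neighbouring prenyl alkene (carbonyl-ene or iminium-ene), and the alkenylboronic acid may protodeboronate. The fallback uses known chemistry, sets out from 5 and comes back at 8. Addition of Me2C=CHMgBr (4 equiv, THF, 0 °C to rt; two equivalents are consumed by the hydroxyl groups) gives 5-bromo-3-(1-hydroxy-3-methylbut-2-en-1-yl)-4-(3-methylbut-2-en-1-yl)benzene-1,2-diol F4. Warming F4 in toluene at 80 °C with a catalytic amount of pyridinium p-toluenesulfonate dehydrates it to the same ortho-quinone methide 7, which electrocyclizes to 8.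

**Further compounds**
F1 | step 2 | 1,2-dibromo-4,5-bis(methoxymethoxy)benzene | COCOc1cc(Br)c(Br)cc1OCOC
F2 | step 2 | 5,6-dibromo-2,3-bis(methoxymethoxy)benzaldehyde | COCOc1cc(Br)c(Br)c(C=O)c1OCOC
F3 | step 3 | 5-bromo-2,3-dihydroxy-6-(prop-2-en-1-yl)benzaldehyde | C=CCc1c(Br)cc(O)c(O)c1C=O
F4 | step 4 | 5-bromo-3-(1-hydroxy-3-methylbut-2-en-1-yl)-4-(3-methylbut-2-en-1-yl)benzene-1,2-diol (racemic) | CC(C)=CCc1c(Br)cc(O)c(O)c1C(O)C=C(C)C
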